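**Plan**

- The retrosynthesis first cuts the two ArCH2–Ar bonds at ring B: the ring C CH2–ring B bond (last bond made), then the ring A CH2–ring B bond.
- Ring C is then cut at C5–C(=O)Pr (O→C acyl shift) and at C6–C1 and C2–C3 (benzannulation), leading back to 3-methoxy-2-methylcyclobutenone and a siloxyalkyne that already carries the bridge carbon.
- The enabling feature is ring C itself: C1 (bridge) lies between the free OH groups at C2 and C6, C3 carries methyl, and the C4 OMe sits beside the C5 butanoyl group. The annulation delivers the oxygens at C6, C2 and C4 as OH, OSi and OMe and leaves C5 as the only ring CH.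
- Forward: cyclobutenone and alkyne (steps 1–4), ring C closed (step 5), butanoyl installed via bromide, ester and acyl shift (steps 6–8), desilylation (step 9). Ring A comes from acylation and selective methylation of methylphloroglucinol and is joined to ring B through a Mannich base (steps 10–13); the last bridge is made in step 14.
- The target has no stereocentre; only regiochemistry has to be controlled.

Key step: step 5

Remark: ring A is the aspidinol-type ring (bridge between OMe and OH), ring B the central acetyl ring, ring C the ring whose bridge lies between two OH groups. Ring C is numbered C1 (bridge-bearing carbon), C2 (OH), C3 (Me), C4 (OMe), C5 (butanoyl), C6 (OH). The central ring is assumed to be the 2,4,6-trihydroxyacetophenone tautomer drawn in the SMILES.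

**Step 1**
Reactants: 1 1-ethoxypropyne; 2 acetyl chloride
Product: 4 3-ethoxy-2-methylcyclobut-2-en-1-one, via ketene 3 (not isolated)
Conditions: Et3N, MeCN, 0 °C → rt, slow addition of 2
Reagents that add atoms: none
Why: Et3N dehydrochlorinates acetyl chloride to ketene, which the electron-rich ynol ether traps in a thermal (2+2) ketene–alkyne cycloaddition; the methyl-bearing alkyne carbon attacks the ketene carbonyl carbon, so OEt ends at C3 and methyl at C2.

**Step 2**
Reactants: 4 3-ethoxy-2-methylcyclobut-2-en-1-one
Product: 5 2-methylcyclobutane-1,3-dione (enol form 3-hydroxy-2-methylcyclobut-2-en-1-one)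
Conditions: 2 M aq. HCl, 0 °C → rt
Reagents that add atoms: water, O
Why: Vinylogous ester hydrolysis (C-protonation, addition of water, loss of ethanol) should give the symmetrical dione as its enol, and the cold acidic medium avoids retro-Claisen opening of the strained ring.

**Step 3**
Reactants: 5 2-methylcyclobutane-1,3-dione
Product: 6 3-methoxy-2-methylcyclobut-2-en-1-one
Conditions: Me3SiCHN2, MeOH–toluene, 0 °C
Reagents that add atoms: (trimethylsilyl)diazomethane, C[Si](C)(C)C=[N+]=[N-]
Why: O-methylation of the strongly acidic vinylogous acid by a diazoalkane proceeds without base, and because the dione is symmetrical only one enol ether can form.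

**Step 4**
Reactants: 7 ethyl 2-(benzyloxy)acetate
Product: 10 {[3-(benzyloxy)prop-1-yn-1-yl]oxy}triisopropylsilane, via lithium 3-(benzyloxy)-1,1-dibromoprop-1-en-2-olate 8 (not isolated), via lithium 3-(benzyloxy)prop-1-yn-1-olate 9 (not isolated)
Conditions: CH2Br2, LiTMP (lithium 2,2,6,6-tetramethylpiperidide), THF, −78 °C; then LiN(SiMe3)2; then n-BuLi, −78 → 0 °C; then iPr3SiOTf, −78 °C → rt
Reagents that add atoms: dibromomethane, BrCBr; triisopropylsilyl trifluoromethanesulfonate, CC(C)[Si](OS(=O)(=O)C(F)(F)F)(C(C)C)C(C)C
Why: Kowalski ester homologation: LiCHBr2 adds to the ester, the derived dibromo enolate undergoes Br–Li exchange and 1,2-shift of the benzyloxymethyl group to the ynolate, and the hard silyl triflate silylates it on oxygen.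

**Step 5**
Reactants: 6 3-methoxy-2-methylcyclobut-2-en-1-one; 10 {[3-(benzyloxy)prop-1-yn-1-yl]oxy}triisopropylsilane
Product: 15 2-[(benzyloxy)methyl]-5-methoxy-4-methyl-3-[(triisopropylsilyl)oxy]phenol, via vinylketene 11 (not isolated), via 4-vinylcyclobutenone 12 (not isolated), via dienylketene 13 (not isolated), via cyclohexa-2,4-dienone 14 (not isolated)
Conditions: 10 (1.2 equiv), toluene, 80 °C then 110 °C, sealed tube
Reagents that add atoms: none
Why: Heating opens cyclobutenone 6 by four-electron electrocyclic cleavage of its C(=O)–CH2 bond to vinylketene 11, whose ketene C=C adds across the siloxyalkyne in a (2+2) cycloaddition that forms C6–C1 and C2–C3 and gives 4-vinylcyclobutenone 12. A second four-electron opening gives dienylketene 13, and ring C closes by a thermal six-electron (disrotatory) electrocyclization joining the ketene carbon C6 to the terminal CH2 (C5); tautomerization of cyclohexadienone 14 gives the phenol. This is the Danheiser benzannulation of a cyclobutenone with a siloxyalkyne, applied to a 3-alkoxycyclobutenone, whose vinylogous ester stabilization is the reason for finishing at 110 °C. No stereocentre is formed in the product; the quaternary carbon of 12 is racemic and disappears on ring opening. The one selectivity required is the orientation of the (2+2) step, and the polarization of the ynol ether secures it: the nucleophilic carbon remote from oxygen attacks the electrophilic ketene carbonyl carbon, so the OSi-bearing carbon ends next to the methyl-bearing C3. The ketene oxygen therefore emerges as free OH at C6, the alkyne oxygen as OSi at C2 and the cyclobutenone oxygen as OMe at C4, with C5 the only ring CH.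

**Step 6**
Reactants: 15 2-[(benzyloxy)methyl]-5-methoxy-4-methyl-3-[(triisopropylsilyl)oxy]phenol
Product: 16 2-[(benzyloxy)methyl]-6-bromo-5-methoxy-4-methyl-3-[(triisopropylsilyl)oxy]phenol
Conditions: NBS, NaHCO3, CH2Cl2, −20 → 0 °C
Reagents that add atoms: N-bromosuccinimide, O=C1CCC(=O)N1Br
Why: Electrophilic aromatic bromination should occur at C5, the only unsubstituted ring carbon (ortho to OH and OMe, para to OSi), while the bicarbonate keeps HBr from ionizing the benzylic ether.

**Step 7**
Reactants: 16 2-[(benzyloxy)methyl]-6-bromo-5-methoxy-4-methyl-3-[(triisopropylsilyl)oxy]phenol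
Product: 17 2-[(benzyloxy)methyl]-6-bromo-5-methoxy-4-methyl-3-[(triisopropylsilyl)oxy]phenyl butanoate
Conditions: butanoyl chloride, Et3N, DMAP (cat.), CH2Cl2, 0 °C → rt
Reagents that add atoms: butanoyl chloride, CCCC(Cl)=O
Why: DMAP-catalysed O-acylation of the hindered phenol masks the acidic OH and places the butanoyl group on the oxygen next to the carbon to be metalated; a Lewis-acid Friedel–Crafts acylation is avoided because it would ionize the benzylic ether.

**Step 8**
Reactants: 17 2-[(benzyloxy)methyl]-6-bromo-5-methoxy-4-methyl-3-[(triisopropylsilyl)oxy]phenyl butanoate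
Product: 19 1-{3-[(benzyloxy)methyl]-2-hydroxy-6-methoxy-5-methyl-4-[(triisopropylsilyl)oxy]phenyl}butan-1-one, via aryllithium 18 (not isolated)
Conditions: n-BuLi, THF–Et2O, −100 → −40 °C; aq. NH4Cl
Reagents that add atoms: none
Why: Bromine–lithium exchange under Parham conditions outruns addition to the ester, and the aryllithium attacks the neighbouring ester carbonyl in an anionic ortho-Fries 1,3 O→C acyl shift, giving the chelated lithium phenoxide of the ortho-hydroxyaryl ketone, which resists further addition.

**Step 9**
Reactants: 19 1-{3-[(benzyloxy)methyl]-2-hydroxy-6-methoxy-5-methyl-4-[(triisopropylsilyl)oxy]phenyl}butan-1-one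
Product: 20 1-{3-[(benzyloxy)methyl]-2,4-dihydroxy-6-methoxy-5-methylphenyl}butan-1-one
Conditions: Bu4NF, AcOH, THF, 0 °C
Reagents that add atoms: none
Why: Fluoride cleaves the aryl silyl ether, the acetic acid buffer keeps the liberated phenoxide from expelling benzyloxide, and the benzyl ether and ketone are untouched.

**Step 10**
Reactants: 21 2-methylbenzene-1,3,5-triol (2,4,6-trihydroxytoluene)
Product: 22 1-(2,4,6-trihydroxy-3-methylphenyl)butan-1-one
Conditions: butanoyl chloride, AlCl3, PhNO2–CH2Cl2, 0 → 40 °C; aq. HCl work-up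
Reagents that add atoms: butanoyl chloride, CCCC(Cl)=O
Why: Friedel–Crafts acylation of the phloroglucinol nucleus; the two free ring positions are equivalent and the first acyl group deactivates the ring toward a second.

**Step 11**
Reactants: 22 1-(2,4,6-trihydroxy-3-methylphenyl)butan-1-one
Product: 23 1-(2,6-dihydroxy-4-methoxy-3-methylphenyl)butan-1-one (aspidinol)
Conditions: Me2SO4 (1.0 equiv), K2CO3 (1.0 equiv), acetone, rt
Reagents that add atoms: dimethyl sulfate, COS(=O)(=O)OC
Why: Selective Williamson methylation: the 4-OH, para to the ketone and not hydrogen-bonded to it, is the most acidic and accessible hydroxyl, so one equivalent of Me2SO4 should give the 4-methyl ether.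

**Step 12**
Reactants: 23 1-(2,6-dihydroxy-4-methoxy-3-methylphenyl)butan-1-one
Product: 24 1-{3-[(dimethylamino)methyl]-2,6-dihydroxy-4-methoxy-5-methylphenyl}butan-1-one
Conditions: 37% aq. CH2O, 40% aq. Me2NH, EtOH, 0 °C → rt
Reagents that add atoms: formaldehyde, C=O; dimethylamine, CNC
Why: Phenolic Mannich reaction at the single free ring carbon of ring A, which lies ortho to OH and to OMe.

**Step 13**
Reactants: 24 1-{3-[(dimethylamino)methyl]-2,6-dihydroxy-4-methoxy-5-methylphenyl}butan-1-one; 25 1-(2,4,6-trihydroxyphenyl)ethan-1-one (2,4,6-trihydroxyacetophenone)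
Product: 27 1-{3-[(3-acetyl-2,4,6-trihydroxyphenyl)methyl]-2,6-dihydroxy-4-methoxy-5-methylphenyl}butan-1-one, via ring A ortho-quinone methide 26 (not isolated)
Conditions: 25 (3 equiv), 1,4-dioxane, 100 °C
Reagents that add atoms: none
Why: Thermal loss of dimethylamine from the phenolic Mannich base gives the ortho-quinone methide, which the phloroglucinol nucleus of 25 captures by conjugate C-alkylation; the excess of 25 suppresses double alkylation.

**Step 14**
Reactants: 20 1-{3-[(benzyloxy)methyl]-2,4-dihydroxy-6-methoxy-5-methylphenyl}butan-1-one; 27 1-{3-[(3-acetyl-2,4,6-trihydroxyphenyl)methyl]-2,6-dihydroxy-4-methoxy-5-methylphenyl}butan-1-one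
Product: 29 the target CNP0184345.0, via ring C ortho-quinone methide 28 (not isolated)
Conditions: 27 (1.2 equiv), TsOH·H2O (0.2 equiv), 1,4-dioxane, 40 °C
Reagents that add atoms: none
Why: Acid-catalysed ionization of the ortho-hydroxybenzyl ether (benzylic cation stabilized by two ortho OH and the para OMe) gives the ortho-quinone methide, which the only free ring carbon of 27 captures in a Friedel–Crafts alkylation; 20 has no free ring carbon and so cannot self-condense on carbon.

**Compound list**

1 | 1-ethoxypropyne | CCOC#CC | starting material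
2 | acetyl chloride | CC(Cl)=O | starting material
3 | ketene | C=C=O | intermediate (not isolated)
4 | 3-ethoxy-2-methylcyclobut-2-en-1-one | CCOC1=C(C)C(=O)C1 | intermediate
5 | 2-methylcyclobutane-1,3-dione, drawn as its enol 3-hydroxy-2-methylcyclobut-2-en-1-one | CC1=C(O)CC1=O | intermediate
6 | 3-methoxy-2-methylcyclobut-2-en-1-one | COC1=C(C)C(=O)C1 | intermediate
7 | ethyl 2-(benzyloxy)acetate | CCOC(=O)COCc1ccccc1 | starting material
8 | lithium 3-(benzyloxy)-1,1-dibromoprop-1-en-2-olate | [Li+].[O-]C(COCc1ccccc1)=C(Br)Br | intermediate (not isolated)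
9 | lithium 3-(benzyloxy)prop-1-yn-1-olate | [Li+].[O-]C#CCOCc1ccccc1 | intermediate (not isolated)
10 | {[3-(benzyloxy)prop-1-yn-1-yl]oxy}triisopropylsilane | CC(C)[Si](OC#CCOCc1ccccc1)(C(C)C)C(C)C | intermediate
11 | 3-methoxy-2-methylbuta-1,3-dien-1-one (vinylketene) | COC(=C)C(C)=C=O | intermediate (not isolated)
12 | 2-[(benzyloxy)methyl]-4-(1-methoxyethenyl)-4-methyl-3-[(triisopropylsilyl)oxy]cyclobut-2-en-1-one (racemic) | O=C1C(COCc2ccccc2)=C(O[Si](C(C)C)(C(C)C)C(C)C)C1(C)C(=C)OC | intermediate (not isolated)
13 | (3E)-2-[(benzyloxy)methyl]-5-methoxy-4-methyl-3-[(triisopropylsilyl)oxy]hexa-1,3,5-trien-1-one (dienylketene, ketene and vinyl groups cis) | O=C=C(COCc1ccccc1)/C(O[Si](C(C)C)(C(C)C)C(C)C)=C(C)\C(=C)OC | intermediate (not isolated)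
14 | 2-[(benzyloxy)methyl]-5-methoxy-4-methyl-3-[(triisopropylsilyl)oxy]cyclohexa-2,4-dien-1-one | O=C1CC(OC)=C(C)C(O[Si](C(C)C)(C(C)C)C(C)C)=C1COCc1ccccc1 | intermediate (not isolated)
15 | 2-[(benzyloxy)methyl]-5-methoxy-4-methyl-3-[(triisopropylsilyl)oxy]phenol | COc1cc(O)c(COCc2ccccc2)c(O[Si](C(C)C)(C(C)C)C(C)C)c1C | intermediate
16 | 2-[(benzyloxy)methyl]-6-bromo-5-methoxy-4-methyl-3-[(triisopropylsilyl)oxy]phenol | COc1c(Br)c(O)c(COCc2ccccc2)c(O[Si](C(C)C)(C(C)C)C(C)C)c1C | intermediate
17 | 2-[(benzyloxy)methyl]-6-bromo-5-methoxy-4-methyl-3-[(triisopropylsilyl)oxy]phenyl butanoate | CCCC(=O)Oc1c(Br)c(OC)c(C)c(O[Si](C(C)C)(C(C)C)C(C)C)c1COCc1ccccc1 | intermediate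
18 | 2-[(benzyloxy)methyl]-6-lithio-5-methoxy-4-methyl-3-[(triisopropylsilyl)oxy]phenyl butanoate (aryllithium) | CCCC(=O)Oc1c([Li])c(OC)c(C)c(O[Si](C(C)C)(C(C)C)C(C)C)c1COCc1ccccc1 | intermediate (not isolated)
19 | 1-{3-[(benzyloxy)methyl]-2-hydroxy-6-methoxy-5-methyl-4-[(triisopropylsilyl)oxy]phenyl}butan-1-one | CCCC(=O)c1c(O)c(COCc2ccccc2)c(O[Si](C(C)C)(C(C)C)C(C)C)c(C)c1OC | intermediate
20 | 1-{3-[(benzyloxy)methyl]-2,4-dihydroxy-6-methoxy-5-methylphenyl}butan-1-one | CCCC(=O)c1c(O)c(COCc2ccccc2)c(O)c(C)c1OC | intermediate
21 | 2-methylbenzene-1,3,5-triol (2,4,6-trihydroxytoluene) | Cc1c(O)cc(O)cc1O | starting material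
22 | 1-(2,4,6-trihydroxy-3-methylphenyl)butan-1-one | CCCC(=O)c1c(O)cc(O)c(C)c1O | intermediate
23 | 1-(2,6-dihydroxy-4-methoxy-3-methylphenyl)butan-1-one (aspidinol) | CCCC(=O)c1c(O)cc(OC)c(C)c1O | intermediate
24 | 1-{3-[(dimethylamino)methyl]-2,6-dihydroxy-4-methoxy-5-methylphenyl}butan-1-one | CCCC(=O)c1c(O)c(CN(C)C)c(OC)c(C)c1O | intermediate
25 | 1-(2,4,6-trihydroxyphenyl)ethan-1-one (2,4,6-trihydroxyacetophenone) | CC(=O)c1c(O)cc(O)cc1O | starting material
26 | 2-butanoyl-3-hydroxy-5-methoxy-4-methyl-6-methylidenecyclohexa-2,4-dien-1-one (ring A ortho-quinone methide) | CCCC(=O)C1=C(O)C(C)=C(OC)C(=C)C1=O | intermediate (not isolated)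
27 | 1-{3-[(3-acetyl-2,4,6-trihydroxyphenyl)methyl]-2,6-dihydroxy-4-methoxy-5-methylphenyl}butan-1-one (ring A–ring B dimer) | CCCC(=O)c1c(O)c(C)c(OC)c(Cc2c(O)cc(O)c(C(C)=O)c2O)c1O | intermediate
28 | 4-butanoyl-5-hydroxy-3-methoxy-2-methyl-6-methylidenecyclohexa-2,4-dien-1-one (ring C ortho-quinone methide) | CCCC(=O)C1=C(O)C(=C)C(=O)C(C)=C1OC | intermediate (not isolated)
29 | 1-{3-[(3-acetyl-5-{[3-butanoyl-2,4-dihydroxy-6-methoxy-5-methylphenyl]methyl}-2,4,6-trihydroxyphenyl)methyl]-2,4-dihydroxy-6-methoxy-5-methylphenyl}butan-1-one (CNP0184345.0, achiral) | CCCC(=O)c1c(O)c(C)c(OC)c(Cc2c(O)c(Cc3c(O)c(C)c(OC)c(C(=O)CCC)c3O)c(O)c(C(C)=O)c2O)c1O | target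

Total step count: 14 steps.
Longest linear sequence: 9 steps (steps 1, 2, 3, 5, 6, 7, 8, 9, 14, from 1-ethoxypropyne).

**Steps most likely to fail**

Step 5. The vinylogous ester character of 6 may make the first ring opening slow, so that decomposition of 6, or acylation of the product phenol by the vinylketene, competes with the annulation. The fallback generates the same vinylketene 11 by dehydrochlorination instead of electrocyclic opening. Purchased methyl 2-methyl-3-oxobutanoate F1 would be converted with HC(OMe)3 and catalytic H2SO4 in MeOH into methyl (E)-3-methoxy-2-methylbut-2-enoate F2 (the geometry is lost later and is of no consequence). Saponification with LiOH in aqueous THF would give (E)-3-methoxy-2-methylbut-2-enoic acid F3, and oxalyl chloride with catalytic DMF would give (E)-3-methoxy-2-methylbut-2-enoyl chloride F4. Slow addition of Et3N to F4 and 10 in CH2Cl2 at room temperature should cause 1,4-elimination to 11 and its (2+2) cycloaddition with the siloxyalkyne. The fallback sets out from 10 and returns to the route at 12, which on brief heating in toluene passes through 13 and 14 to 15.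

Step 8. The alkyllithium may add to, or enolize, the aryl butanoate faster than it exchanges bromine, or the aryllithium may be protonated before the acyl group migrates. The fallback replaces the intramolecular acyl shift by an intermolecular addition and sets out from 16. Deprotonation of the phenol with MeLi, bromine–lithium exchange with t-BuLi in THF at −78 °C and addition of butanal should give racemic 1-{3-[(benzyloxy)methyl]-2-hydroxy-6-methoxy-5-methyl-4-[(triisopropylsilyl)oxy]phenyl}butan-1-ol F5. Oxidation of the benzylic alcohol with Dess–Martin periodinane buffered with NaHCO3 returns to the route at 19.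

Step 14. Under acid the ring A–ring B bridge already present in 27 may fragment by retro-Friedel–Crafts reaction and recombine, scrambling the bridges, while ionization of the acyl-deactivated benzyl ether is slow. The fallback reverses the order of bridging so that no preformed bridge is exposed to acid. It sets out from 20, which would be ionized under the same acid in the presence of an excess of 25 to give 1-{3-[(3-acetyl-2,4,6-trihydroxyphenyl)methyl]-2,4-dihydroxy-6-methoxy-5-methylphenyl}butan-1-one F6, the ring B–ring C dimer. Heating F6 with Mannich base 24 in 1,4-dioxane, as in step 13, alkylates its single free ring carbon without acid and returns to the route at 29.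

**Further compounds**

F1 | step 5 | methyl 2-methyl-3-oxobutanoate (purchased) | COC(=O)C(C)C(C)=O
F2 | step 5 | methyl (E)-3-methoxy-2-methylbut-2-enoate | CO/C(C)=C(\C)C(=O)OC
F3 | step 5 | (E)-3-methoxy-2-methylbut-2-enoic acid | CO/C(C)=C(\C)C(=O)O
F4 | step 5 | (E)-3-methoxy-2-methylbut-2-enoyl chloride | CO/C(C)=C(\C)C(Cl)=O
F5 | step 8 | 1-{3-[(benzyloxy)methyl]-2-hydroxy-6-methoxy-5-methyl-4-[(triisopropylsilyl)oxy]phenyl}butan-1-ol (racemic) | CCCC(O)c1c(O)c(COCc2ccccc2)c(O[Si](C(C)C)(C(C)C)C(C)C)c(C)c1OC
F6 | step 14 | 1-{3-[(3-acetyl-2,4,6-trihydroxyphenyl)methyl]-2,4-dihydroxy-6-methoxy-5-methylphenyl}butan-1-one | CCCC(=O)c1c(O)c(Cc2c(O)cc(O)c(C(C)=O)c2O)c(O)c(C)c1OC
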